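Numbering and enabling feature: C1 = quaternary ring carbon, C2–C4 = ring CH2, C5 = ring alkene carbon, C6 = carbinol carbon, C7 = exocyclic CH, C8 = tether CH2, C9 = ketone carbon (primes for the second half). In ring A (C1–C6) and ring B (C1′–C6′) the allylic carbinol C6 lies between quaternary C1 and C5 of the exocyclic C5=C7 alkene, which holds C6 cis and C4 trans to the C8 chain; each ring is thus a 2-alkylidenecyclohexanol, the product expected when a C5 alkenylmetal adds to a C6 aldehyde carried by C1.
Cuts: first C5–C6 and C5′–C6′ (both rings open to an acyclic (Z,Z)-bis(vinyl iodide) diketo dialdehyde); then C4–C5 and C4′–C5′ (two enantiomeric alkylboranes and the six-carbon bis(1,1-dibromoalkene) C5–C7–C8–C8′–C7′–C5′); then, in each quaternary fragment, C1–C2, C1–CH3 and the CH2–CH= bond of the prenyl ketone arm.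
Forward order: each quaternary fragment is made in six steps, the chain is joined by two successive trans-selective B-alkyl Suzuki couplings onto 1,1,6,6-tetrabromohexa-1,5-diene, bromine is exchanged for iodine, the diols are unmasked and oxidised, and rings A and B close last, together, in one operation.
Stereochemistry: the target is meso, so C1 and C1′ are made with opposite configurations from (R)- and (S)-ethyl 4-chloro-3-hydroxybutanoate by Fráter–Seebach methylation then allylation, the C9 carbinol acting as a relay that is later oxidised away. The alkene geometry follows from the order in which the two bromines of each dibromoalkene are replaced, and C6 and C6′ are set under the control of C1 and C1′ during ring closure.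
Key step: step 19

Remark: succinaldehyde 22 is taken as the freshly distilled commercial dialdehyde (it is equally released from 2,5-dimethoxytetrahydrofuran by hot water), and minor C2 epimers from steps 4 and 10 are assumed to be removed by chromatography before the fragments are joined.

Step 1
Reactants: 1 ethyl (3R)-4-chloro-3-hydroxybutanoate
Product: 2 ethyl 2-[(2R)-oxiran-2-yl]acetate
Conditions: Ag2O (1.2 equiv), DME, 60 °C, dark
Reagents that add atoms: none
Why: Silver-assisted halohydrin-to-epoxide closure (intramolecular Williamson etherification) takes up chloride and the proton without a soluble alkoxide base, so the β,γ-epoxy ester should not open by E1cB to the 4-hydroxycrotonate, and the stereocentre, not being a reacting atom, keeps its configuration.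

Step 2
Reactants: 2 ethyl 2-[(2R)-oxiran-2-yl]acetate; 3 (2-methylprop-1-en-1-yl)magnesium bromide
Product: 4 ethyl (3S)-3-hydroxy-6-methylhept-5-enoate
Conditions: 3 (1.5 equiv), CuI (10 mol%), THF, −40 to −20 °C; aq NH4Cl
Reagents that add atoms: none
Why: Copper-catalysed SN2 opening of a terminal epoxide by an alkenyl Grignard reagent occurs at the CH2 terminus faster than addition to the ester at low temperature, so the carbinol centre is carried over unchanged (its descriptor becomes S only because the priorities change) and the CH2CH=CMe2 arm is in place.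

Step 3
Reactants: 4 ethyl (3S)-3-hydroxy-6-methylhept-5-enoate; 5 iodomethane
Product: 7 ethyl (2S,3S)-3-hydroxy-2,6-dimethylhept-5-enoate, via dilithium alkoxide enolate 6 (not isolated)
Conditions: LiN(i-Pr)2 (2.2 equiv), THF, −78 to −20 °C; then 5, DMPU, −78 to −10 °C; aq NH4Cl
Reagents that add atoms: none
Why: Fráter–Seebach alkylation: the lithium-chelated alkoxide enolate 6 should be methylated on the face anti to the C4 chain of the carbinol carbon, which sets C2 as S (anti product).

Step 4
Reactants: 7 ethyl (2S,3S)-3-hydroxy-2,6-dimethylhept-5-enoate; 8 allyl bromide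
Product: 10 ethyl (2S,3S)-3-hydroxy-2,6-dimethyl-2-(prop-2-en-1-yl)hept-5-enoate, via dilithium alkoxide enolate 9 (not isolated)
Conditions: LiN(i-Pr)2 (2.5 equiv), THF, −78 to −10 °C; then 8, DMPU, −78 to 0 °C; aq NH4Cl
Reagents that add atoms: none
Why: Second Fráter–Seebach alkylation: the chelated, fully substituted enolate 9 should again take up the electrophile anti to the carbinol substituent, so the order methyl-then-allyl fixes the quaternary carbon (future C1) with allyl anti and methyl syn to the hydroxyl.

Step 5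
Reactants: 10 ethyl (2S,3S)-3-hydroxy-2,6-dimethyl-2-(prop-2-en-1-yl)hept-5-enoate
Product: 11 (2R,3S)-2,6-dimethyl-2-(prop-2-en-1-yl)hept-5-ene-1,3-diol
Conditions: LiAlH4, THF, 0 °C to rt; H2O, aq NaOH
Reagents that add atoms: none
Why: Hydride reduction of the ester by LiAlH4 gives the primary alcohol (future C6) without touching either alkene or the two stereocentres.

Step 6
Reactants: 11 (2R,3S)-2,6-dimethyl-2-(prop-2-en-1-yl)hept-5-ene-1,3-diol
Product: 12 (4S,5R)-2,2,5-trimethyl-4-(3-methylbut-2-en-1-yl)-5-(prop-2-en-1-yl)-1,3-dioxane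
Conditions: 2,2-dimethoxypropane, PPTS (cat.), CH2Cl2, rt
Reagents that add atoms: 2,2-dimethoxypropane, COC(C)(C)OC
Why: Acid-catalysed transacetalisation closes the six-membered acetonide, which masks both hydroxyls against 9-BBN, aqueous base and tert-butyllithium.

Step 7
Reactants: 13 ethyl (3S)-4-chloro-3-hydroxybutanoate
Product: 14 ethyl 2-[(2S)-oxiran-2-yl]acetate
Conditions: Ag2O (1.2 equiv), DME, 60 °C, dark
Reagents that add atoms: none
Why: Silver-assisted halohydrin-to-epoxide closure (intramolecular Williamson etherification) as in step 1, here on the S enantiomer, whose stereocentre is again not a reacting atom.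

Step 8
Reactants: 14 ethyl 2-[(2S)-oxiran-2-yl]acetate; 3 (2-methylprop-1-en-1-yl)magnesium bromide
Product: 15 ethyl (3R)-3-hydroxy-6-methylhept-5-enoate
Conditions: 3 (1.5 equiv), CuI (10 mol%), THF, −40 to −20 °C; aq NH4Cl
Reagents that add atoms: none
Why: Copper-catalysed SN2 epoxide opening at the CH2 terminus as in step 2 gives the mirror-image β-hydroxy ester with the carbinol centre untouched.

Step 9
Reactants: 15 ethyl (3R)-3-hydroxy-6-methylhept-5-enoate; 5 iodomethane
Product: 17 ethyl (2R,3R)-3-hydroxy-2,6-dimethylhept-5-enoate, via dilithium alkoxide enolate 16 (not isolated)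
Conditions: LiN(i-Pr)2 (2.2 equiv), THF, −78 to −20 °C; then 5, DMPU, −78 to −10 °C; aq NH4Cl
Reagents that add atoms: none
Why: Fráter–Seebach alkylation of the chelated enolate 16 anti to the carbinol substituent, the mirror image of step 3, sets C2 as R.

Step 10
Reactants: 17 ethyl (2R,3R)-3-hydroxy-2,6-dimethylhept-5-enoate; 8 allyl bromide
Product: 19 ethyl (2R,3R)-3-hydroxy-2,6-dimethyl-2-(prop-2-en-1-yl)hept-5-enoate, via dilithium alkoxide enolate 18 (not isolated)
Conditions: LiN(i-Pr)2 (2.5 equiv), THF, −78 to −10 °C; then 8, DMPU, −78 to 0 °C; aq NH4Cl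
Reagents that add atoms: none
Why: Second Fráter–Seebach alkylation, the mirror image of step 4, should place allyl anti to the hydroxyl and so give the quaternary carbon (future C1′) antipodal to that of 10.

Step 11
Reactants: 19 ethyl (2R,3R)-3-hydroxy-2,6-dimethyl-2-(prop-2-en-1-yl)hept-5-enoate
Product: 20 (2S,3R)-2,6-dimethyl-2-(prop-2-en-1-yl)hept-5-ene-1,3-diol
Conditions: LiAlH4, THF, 0 °C to rt; H2O, aq NaOH
Reagents that add atoms: none
Why: Hydride reduction of the ester by LiAlH4 as in step 5 leaves alkenes and stereocentres untouched.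

Step 12
Reactants: 20 (2S,3R)-2,6-dimethyl-2-(prop-2-en-1-yl)hept-5-ene-1,3-diol
Product: 21 (4R,5S)-2,2,5-trimethyl-4-(3-methylbut-2-en-1-yl)-5-(prop-2-en-1-yl)-1,3-dioxane
Conditions: 2,2-dimethoxypropane, PPTS (cat.), CH2Cl2, rt
Reagents that add atoms: 2,2-dimethoxypropane, COC(C)(C)OC
Why: Acid-catalysed transacetalisation as in step 6 gives the enantiomeric acetonide.

Step 13
Reactants: 22 succinaldehyde; 23 tetrabromomethane
Product: 25 1,1,6,6-tetrabromohexa-1,5-diene, via dibromomethylidene ylide 24 (not isolated)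
Conditions: PPh3 (8 equiv), 23 (4 equiv), CH2Cl2, 0 °C; then 22, 0 °C
Reagents that add atoms: none
Why: Twofold Ramirez dibromoolefination (first stage of the Corey–Fuchs sequence): ylide 24, made from CBr4 and PPh3, converts both formyl groups into 1,1-dibromoalkenes, with no stereocentre or alkene geometry at stake.

Step 14
Reactants: 12 (4S,5R)-2,2,5-trimethyl-4-(3-methylbut-2-en-1-yl)-5-(prop-2-en-1-yl)-1,3-dioxane; 25 1,1,6,6-tetrabromohexa-1,5-diene
Product: 27 (4S,5R)-2,2,5-trimethyl-4-(3-methylbut-2-en-1-yl)-5-[(4Z)-4,9,9-tribromonona-4,8-dien-1-yl]-1,3-dioxane, via B-alkyl-9-BBN adduct 26 (not isolated)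
Conditions: 9-BBN, THF, rt; then 25 (3 equiv), Pd(dppf)Cl2 (5 mol%), AsPh3, Cs2CO3, DMF/H2O, rt
Reagents that add atoms: none
Why: 9-BBN hydroborates only the monosubstituted alkene at its terminus, and the B-alkyl Suzuki–Miyaura coupling should then replace the bromine trans to the chain of one dibromoalkene, because zerovalent palladium inserts faster into the less hindered trans C–Br bond and far more slowly into the bromoalkene formed, while the excess of 25 keeps the reaction to one terminus.

Step 15
Reactants: 21 (4R,5S)-2,2,5-trimethyl-4-(3-methylbut-2-en-1-yl)-5-(prop-2-en-1-yl)-1,3-dioxane; 27 (4S,5R)-2,2,5-trimethyl-4-(3-methylbut-2-en-1-yl)-5-[(4Z)-4,9,9-tribromonona-4,8-dien-1-yl]-1,3-dioxane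
Product: 29 (4S,5R)-5-{(4Z,8Z)-4,9-dibromo-12-[(4R,5S)-2,2,5-trimethyl-4-(3-methylbut-2-en-1-yl)-1,3-dioxan-5-yl]dodeca-4,8-dien-1-yl}-2,2,5-trimethyl-4-(3-methylbut-2-en-1-yl)-1,3-dioxane, via B-alkyl-9-BBN adduct 28 (not isolated)
Conditions: 9-BBN, THF, rt; then 27, Pd(dppf)Cl2 (5 mol%), AsPh3, Cs2CO3, DMF/H2O, rt
Reagents that add atoms: none
Why: The same hydroboration and trans-selective B-alkyl Suzuki–Miyaura coupling, now with the enantiomeric borane 28, should engage only the remaining dibromoalkene of 27 at its trans bromine and so join the two antipodal halves into the meso chain.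

Step 16
Reactants: 29 the (Z,Z)-dibromide bis(acetonide) of step 15
Product: 31 (4S,5R)-5-{(4Z,8Z)-4,9-diiodo-12-[(4R,5S)-2,2,5-trimethyl-4-(3-methylbut-2-en-1-yl)-1,3-dioxan-5-yl]dodeca-4,8-dien-1-yl}-2,2,5-trimethyl-4-(3-methylbut-2-en-1-yl)-1,3-dioxane, via bis(alkenyllithium) 30 (not isolated)
Conditions: t-BuLi (4.4 equiv), Et2O, −78 °C; then I2, THF, −78 °C to rt
Reagents that add atoms: iodine, II
Why: Bromine–lithium exchange with tert-butyllithium and iodinolysis of the alkenyllithium both proceed with retention at −78 °C, so the (Z,Z) geometry should be kept while the halide is upgraded for nickel insertion.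

Step 17
Reactants: 31 the (Z,Z)-diiodide bis(acetonide) of step 16
Product: 32 (5S,6R,10Z,14Z,19S,20R)-6,19-bis(hydroxymethyl)-10,15-diiodo-2,6,19,23-tetramethyltetracosa-2,10,14,22-tetraene-5,20-diol
Conditions: PPTS, MeOH, 40 °C
Reagents that add atoms: none
Why: Acid-catalysed transacetalisation to methanol frees both 1,3-diols under conditions too mild to protonate the trisubstituted alkenes or affect the vinyl iodides.

Step 18
Reactants: 32 the diiodo tetraol of step 17
Product: 33 (6R,10Z,14Z,19S)-10,15-diiodo-2,6,19,23-tetramethyl-5,20-dioxotetracosa-2,10,14,22-tetraene-6,19-dicarbaldehyde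
Conditions: Dess–Martin periodinane, NaHCO3, CH2Cl2, 0 °C to rt
Reagents that add atoms: none
Why: Dess–Martin oxidation converts the two primary and two secondary alcohols under non-basic conditions, so the β,γ-unsaturated ketones should not slip into conjugation nor the non-enolisable β-keto aldehydes lose formyl, and the relay carbinol centres at C9 and C9′ are erased while quaternary C1 and C1′ cannot epimerise.

Step 19
Reactants: 33 the heterochiral (Z,Z)-bis(vinyl iodide) diketo dialdehyde of step 18
Product: 34 CNP0297042.2, the (1R,6S,1′S,6′R) meso diol with rings A and B closed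
Conditions: CrCl2 (10 equiv), NiCl2 (1 mol%), degassed DMF, 0.005 M, rt; aqueous work-up
Reagents that add atoms: none
Why: CrCl2 reduces NiCl2 to zerovalent nickel, which inserts into each C5–I bond with retention of the (Z) geometry, the alkenyl group then passes to trivalent chromium, and the alkenylchromium adds to the formyl group on C1, the chromium alkoxide being hydrolysed on work-up. The closest known reaction type is the intramolecular Nozaki–Hiyama–Kishi cyclisation of an iodoalkenyl aldehyde to a 2-alkylidenecycloalkanol. Ring A (C1–C6) and ring B (C1′–C6′) each close in a 6-exo-trig mode, C5 attacking the carbonyl carbon C6 whose oxygen stays outside the ring. C6 is controlled by the preset C1, and C6′ by C1′: allylic 1,3-strain with the cis C8 chain forces the developing C6–O bond axial, and chromium bridging the aldehyde and C9 ketone oxygens holds the acyl group gauche to it (equatorial), so hydroxyl and acyl should end up cis. The step needs aldehyde-over-ketone chemoselectivity, since attack of C5 on C9 would also be a 6-exo closure, and this is secured by the inertness of alkenylchromium reagents toward ketones and isolated alkenes, while high dilution keeps the two ends from coupling between molecules. Because the two halves are mirror images and react independently, the meso diol should result, with the alkene geometry fixed by the (Z)-iodides.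

Compound list
1 | ethyl (3R)-4-chloro-3-hydroxybutanoate | ClC[C@H](O)CC(=O)OCC | starting material
2 | ethyl 2-[(2R)-oxiran-2-yl]acetate | C1O[C@@H]1CC(=O)OCC | intermediate
3 | (2-methylprop-1-en-1-yl)magnesium bromide | CC(C)=C[Mg]Br | starting material
4 | ethyl (3S)-3-hydroxy-6-methylhept-5-enoate | CC(C)=CC[C@H](O)CC(=O)OCC | intermediate
5 | iodomethane | CI | starting material
6 | dilithium alkoxide enolate of 4 (not isolated) | CC(C)=CC[C@H](O[Li])/C=C(\O[Li])OCC | intermediate
7 | ethyl (2S,3S)-3-hydroxy-2,6-dimethylhept-5-enoate | CC(C)=CC[C@H](O)[C@H](C)C(=O)OCC | intermediate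
8 | allyl bromide | C=CCBr | starting material
9 | dilithium alkoxide enolate of 7 (not isolated) | CC(C)=CC[C@H](O[Li])/C(C)=C(\O[Li])OCC | intermediate
10 | ethyl (2S,3S)-3-hydroxy-2,6-dimethyl-2-(prop-2-en-1-yl)hept-5-enoate | CC(C)=CC[C@H](O)[C@](C(=O)OCC)(C)CC=C | intermediate
11 | (2R,3S)-2,6-dimethyl-2-(prop-2-en-1-yl)hept-5-ene-1,3-diol | CC(C)=CC[C@H](O)[C@](CO)(C)CC=C | intermediate
12 | (4S,5R)-2,2,5-trimethyl-4-(3-methylbut-2-en-1-yl)-5-(prop-2-en-1-yl)-1,3-dioxane | CC(C)=CC[C@@H]1OC(C)(C)OC[C@@]1(C)CC=C | intermediate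
13 | ethyl (3S)-4-chloro-3-hydroxybutanoate | ClC[C@@H](O)CC(=O)OCC | starting material
14 | ethyl 2-[(2S)-oxiran-2-yl]acetate | C1O[C@H]1CC(=O)OCC | intermediate
15 | ethyl (3R)-3-hydroxy-6-methylhept-5-enoate | CC(C)=CC[C@@H](O)CC(=O)OCC | intermediate
16 | dilithium alkoxide enolate of 15 (not isolated) | CC(C)=CC[C@@H](O[Li])/C=C(\O[Li])OCC | intermediate
17 | ethyl (2R,3R)-3-hydroxy-2,6-dimethylhept-5-enoate | CC(C)=CC[C@@H](O)[C@@H](C)C(=O)OCC | intermediate
18 | dilithium alkoxide enolate of 17 (not isolated) | CC(C)=CC[C@@H](O[Li])/C(C)=C(\O[Li])OCC | intermediate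
19 | ethyl (2R,3R)-3-hydroxy-2,6-dimethyl-2-(prop-2-en-1-yl)hept-5-enoate | CC(C)=CC[C@@H](O)[C@@](C(=O)OCC)(C)CC=C | intermediate
20 | (2S,3R)-2,6-dimethyl-2-(prop-2-en-1-yl)hept-5-ene-1,3-diol | CC(C)=CC[C@@H](O)[C@@](CO)(C)CC=C | intermediate
21 | (4R,5S)-2,2,5-trimethyl-4-(3-methylbut-2-en-1-yl)-5-(prop-2-en-1-yl)-1,3-dioxane | CC(C)=CC[C@H]1OC(C)(C)OC[C@]1(C)CC=C | intermediate
22 | succinaldehyde (butanedial) | O=CCCC=O | starting material
23 | tetrabromomethane | BrC(Br)(Br)Br | starting material
24 | (dibromomethylidene)triphenylphosphorane (not isolated) | BrC(Br)=P(c1ccccc1)(c1ccccc1)c1ccccc1 | intermediate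
25 | 1,1,6,6-tetrabromohexa-1,5-diene | BrC(Br)=CCCC=C(Br)Br | intermediate
26 | 9-{3-[(4S,5R)-2,2,5-trimethyl-4-(3-methylbut-2-en-1-yl)-1,3-dioxan-5-yl]propyl}-9-borabicyclo[3.3.1]nonane (not isolated) | CC(C)=CC[C@@H]1OC(C)(C)OC[C@@]1(C)CCCB1C2CCCC1CCC2 | intermediate
27 | (4S,5R)-2,2,5-trimethyl-4-(3-methylbut-2-en-1-yl)-5-[(4Z)-4,9,9-tribromonona-4,8-dien-1-yl]-1,3-dioxane | CC(C)=CC[C@@H]1OC(C)(C)OC[C@@]1(C)CCC/C(Br)=C/CCC=C(Br)Br | intermediate
28 | 9-{3-[(4R,5S)-2,2,5-trimethyl-4-(3-methylbut-2-en-1-yl)-1,3-dioxan-5-yl]propyl}-9-borabicyclo[3.3.1]nonane (not isolated) | CC(C)=CC[C@H]1OC(C)(C)OC[C@]1(C)CCCB1C2CCCC1CCC2 | intermediate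
29 | (4Z,8Z)-4,9-dibromododeca-4,8-diene carrying at C1 the (4S,5R)- and at C12 the (4R,5S)-2,2,5-trimethyl-4-(3-methylbut-2-en-1-yl)-1,3-dioxan-5-yl group (meso) | CC(C)=CC[C@@H]1OC(C)(C)OC[C@@]1(C)CCC/C(Br)=C/CC/C=C(Br)/CCC[C@@]2(C)COC(C)(C)O[C@@H]2CC=C(C)C | intermediate
30 | the 4,9-dilithio analogue of 29 (not isolated) | CC(C)=CC[C@@H]1OC(C)(C)OC[C@@]1(C)CCC/C([Li])=C/CC/C=C([Li])/CCC[C@@]2(C)COC(C)(C)O[C@@H]2CC=C(C)C | intermediate
31 | the (4Z,8Z)-4,9-diiodo analogue of 29 (meso) | CC(C)=CC[C@@H]1OC(C)(C)OC[C@@]1(C)CCC/C(I)=C/CC/C=C(I)/CCC[C@@]2(C)COC(C)(C)O[C@@H]2CC=C(C)C | intermediate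
32 | (5S,6R,10Z,14Z,19S,20R)-6,19-bis(hydroxymethyl)-10,15-diiodo-2,6,19,23-tetramethyltetracosa-2,10,14,22-tetraene-5,20-diol | CC(C)=CC[C@H](O)[C@](CO)(C)CCC/C(I)=C/CC/C=C(I)/CCC[C@@](C)(CO)[C@H](O)CC=C(C)C | intermediate
33 | (6R,10Z,14Z,19S)-10,15-diiodo-2,6,19,23-tetramethyl-5,20-dioxotetracosa-2,10,14,22-tetraene-6,19-dicarbaldehyde | CC(C)=CCC(=O)[C@](C=O)(C)CCC/C(I)=C/CC/C=C(I)/CCC[C@](C)(C(=O)CC=C(C)C)C=O | intermediate
34 | CNP0297042.2: (1R,6S,1′S,6′R) meso diol; each ring has methyl and 4-methylpent-3-enoyl on C1, hydroxyl on C6 cis to the acyl group, and a (Z) exocyclic C5=C7 alkene, the rings being joined through C7–C8–C8′–C7′ | CC(C)=CCC(=O)[C@]1(C)CCC/C(=C/CC/C=C2/CCC[C@](C)(C(=O)CC=C(C)C)[C@@H]2O)[C@@H]1O | target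

Total steps: 19. Longest linear sequence: 12 steps (steps 1–6 and 14–19).

Steps most likely to fail

Step 19, the double ring closure. Facial discrimination at the formyl groups may be poor, because a dipole-minimised arrangement with the acyl group axial can compete with the chromium chelate, so that hydroxyl ends trans to acyl in one or both rings. The fallback sets out from 33 and changes how C6 and C6′ are set. The closure is run as before and the C6/C6′-epimer mixture of the cyclised diol F1 is not separated but oxidised with Dess–Martin periodinane to the (Z,Z)-bis(enone) tetraketone F2, in which both carbinol centres are erased. A Luche reduction (NaBH4, CeCl3·7H2O, MeOH, −78 °C) should then deliver hydride 1,2 to the two enone carbonyls only, anti to the acyl group that stands perpendicular to the C6 carbonyl (Felkin–Anh), and so return to the route at 34.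

Step 14, the mono-coupling on the symmetric tetrabromide. The statistical reaction may run on to the doubly coupled homochiral product or lose part of its trans selectivity, giving by-products that separate poorly from 27. The fallback builds the two termini one after the other and sets out from 12 (as its borane 26) and 23. Commercial 4-(tert-butyldimethylsilyloxy)butanal F3 is converted with 23 and PPh3 into tert-butyl[(5,5-dibromopent-4-en-1-yl)oxy]dimethylsilane F4, which has a single dibromoalkene. Coupling of F4 with 26 under the conditions of step 14 should give the (Z)-bromoalkene silyl ether F5, Bu4NF frees the primary alcohol F6, and Dess–Martin oxidation gives the aldehyde F7. A second Ramirez olefination (23, PPh3, Et3N, CH2Cl2, 0 °C) then returns to the route at 27.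

Step 18, the fourfold oxidation. The reaction may stall at partly oxidised stages, and long exposure or purification may let the prenyl double bonds move into conjugation or a formyl group be lost from the β-keto aldehyde. The fallback reaches the two oxidation levels in separate stages and sets out from 32. TBSCl and imidazole should silylate only the primary hydroxyls to give the bis(silyl ether) diol F8, and Dess–Martin oxidation then gives the robust bis(silyl ether) diketone F9, which can be purified and checked for alkene position. HF·pyridine frees the primary alcohols to give the dihydroxy diketone F10, and a short Dess–Martin oxidation of these two alcohols returns to the route at 33, which is taken at once into step 19.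

Further compounds
F1 | step 19 | C6/C6′-epimer mixture of the cyclised diol | CC(C)=CCC(=O)[C@]1(C)CCC/C(=C/CC/C=C2/CCC[C@](C)(C(=O)CC=C(C)C)C2O)C1O
F2 | step 19 | (Z,Z)-bis(enone) tetraketone (C6 and C6′ as ketones) | CC(C)=CCC(=O)[C@]1(C)CCC/C(=C/CC/C=C2/CCC[C@](C)(C(=O)CC=C(C)C)C2=O)C1=O
F3 | step 14 | 4-(tert-butyldimethylsilyloxy)butanal | O=CCCCO[Si](C)(C)C(C)(C)C
F4 | step 14 | tert-butyl[(5,5-dibromopent-4-en-1-yl)oxy]dimethylsilane | BrC(Br)=CCCCO[Si](C)(C)C(C)(C)C
F5 | step 14 | (4S,5R)-5-[(4Z)-4-bromo-8-(tert-butyldimethylsilyloxy)oct-4-en-1-yl]-2,2,5-trimethyl-4-(3-methylbut-2-en-1-yl)-1,3-dioxane | CC(C)=CC[C@@H]1OC(C)(C)OC[C@@]1(C)CCC/C(Br)=C/CCCO[Si](C)(C)C(C)(C)C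
F6 | step 14 | (4Z)-5-bromo-8-[(4S,5R)-2,2,5-trimethyl-4-(3-methylbut-2-en-1-yl)-1,3-dioxan-5-yl]oct-4-en-1-ol | CC(C)=CC[C@@H]1OC(C)(C)OC[C@@]1(C)CCC/C(Br)=C/CCCO
F7 | step 14 | (4Z)-5-bromo-8-[(4S,5R)-2,2,5-trimethyl-4-(3-methylbut-2-en-1-yl)-1,3-dioxan-5-yl]oct-4-enal | CC(C)=CC[C@@H]1OC(C)(C)OC[C@@]1(C)CCC/C(Br)=C/CCC=O
F8 | step 18 | bis(primary tert-butyldimethylsilyl ether) of tetraol 32 | CC(C)=CC[C@H](O)[C@](CO[Si](C)(C)C(C)(C)C)(C)CCC/C(I)=C/CC/C=C(I)/CCC[C@@](C)(CO[Si](C)(C)C(C)(C)C)[C@H](O)CC=C(C)C
F9 | step 18 | bis(silyl ether) diketone (C9 and C9′ as ketones) | CC(C)=CCC(=O)[C@](CO[Si](C)(C)C(C)(C)C)(C)CCC/C(I)=C/CC/C=C(I)/CCC[C@@](C)(CO[Si](C)(C)C(C)(C)C)C(=O)CC=C(C)C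
F10 | step 18 | dihydroxy diketone (free CH2OH on C1 and C1′) | CC(C)=CCC(=O)[C@](CO)(C)CCC/C(I)=C/CC/C=C(I)/CCC[C@@](C)(CO)C(=O)CC=C(C)C
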